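**Plan**
1. Cuts, in retrosynthetic order: the C3–C3a bond of the 2,3-dihydrobenzofuran together with the C–O bond of its hydroxymethyl group; the O1–C2 ether bond; the C7''–C8'' bond of the arylglycerol unit; the aryl-O–C8'' bond.
2. Forward: the erythro arylglycerol β-aryl ether is built first on methyl sinapate (phenol alkylation, glycolate aldol, inversion at C7''). Its diol is held in a temporary dioxane ring, the cinnamate arm becomes a cinnamyl carbonate, iodovanillin (as its dioxolane) is attached through O1–C2, and the dihydrofuran ring is closed last.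
3. Enabling feature: in the ring O1–C2–C3–C3a–C7a, C3a is the only unsubstituted carbon ortho to O1 on the vanillin-derived benzene ring, and C3 carries a one-carbon oxygenated branch. An aryl radical at C3a, tethered through O1–C2, therefore lies 5-exo to a C3=CH2 vinyl group, and one radical event makes C3–C3a, the C3 stereocentre and the CH2–O bond.
4. Stereochemistry: C8'' and C7'' come from the (S)-4-benzyl-2-oxazolidinone auxiliary (syn aldol) and a Mitsunobu inversion at C7'' (erythro, 7''S,8''R); C2 comes from the chiral iridium phosphoramidite catalyst (2R); C3 comes from C2 by substrate control in the ring closure (trans, 3S).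
5. Locants and shorthand: dihydrobenzofuran O1, C2, C3, C3a, C4–C7, C7a; arylglycerol C7'' (benzylic), C8'', C9''; DX = (4S,5R)-4-[3-methoxy-4-(triisopropylsilyloxy)phenyl]-2,2-dimethyl-1,3-dioxan-5-yl.

Key step: step 14

**Step 1**
Reactants: 1 syringaldehyde; 2 methyl (triphenylphosphoranylidene)acetate
Product: 3 methyl (E)-3-(4-hydroxy-3,5-dimethoxyphenyl)acrylate (methyl sinapate)
Conditions: toluene, 90 °C
Reagents that add atoms: none
Why: Wittig olefination with a stabilised ylide tolerates the free phenol and gives the E-cinnamate whose three side-chain carbons become C2, C3 and the hydroxymethyl carbon.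

**Step 2**
Reactants: 4 (S)-4-benzyl-2-oxazolidinone; 5 bromoacetyl bromide
Product: 7 (S)-4-benzyl-3-(bromoacetyl)-2-oxazolidinone, via lithiated oxazolidinone 6 (not isolated)
Conditions: n-BuLi, THF, −78 °C; then 5, −78 to 0 °C
Reagents that add atoms: none
Why: N-acylation of the lithiated auxiliary by the acyl bromide (far more electrophilic than the alkyl bromide) is the standard route to N-acyl oxazolidinones and leaves the C4 stereocentre untouched.

**Step 3**
Reactants: 3 methyl sinapate; 7 (S)-4-benzyl-3-(bromoacetyl)-2-oxazolidinone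
Product: 8 (S)-4-benzyl-3-({2,6-dimethoxy-4-[(E)-3-methoxy-3-oxoprop-1-enyl]phenoxy}acetyl)-2-oxazolidinone
Conditions: K2CO3, acetone, 40 °C
Reagents that add atoms: none
Why: Williamson ether synthesis, in which the acidic, hindered phenoxide displaces the activated α-bromide by SN2 and so forms the aryl-O–C8'' bond before any side-chain stereocentre exists.

**Step 4**
Reactants: 9 vanillin
Product: 10 3-methoxy-4-(triisopropylsilyloxy)benzaldehyde
Conditions: i-Pr3SiCl, imidazole, DMF, 25 °C
Reagents that add atoms: triisopropylsilyl chloride, CC(C)[Si](Cl)(C(C)C)C(C)C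
Why: standard phenol silylation; the triisopropylsilyl ether is chosen because it should survive the later methanolysis, hydride, radical and acidic steps and fall to fluoride at the end.

**Step 5**
Reactants: 8 aryloxyacetyl imide; 10 3-methoxy-4-(triisopropylsilyloxy)benzaldehyde
Product: 12 (4S)-4-benzyl-3-[(2S,3R)-2-{2,6-dimethoxy-4-[(E)-3-methoxy-3-oxoprop-1-enyl]phenoxy}-3-hydroxy-3-(3-methoxy-4-triisopropylsilyloxyphenyl)propanoyl]-2-oxazolidinone, via Z-boron enolate 11 (not isolated)
Conditions: Bu2BOTf, i-Pr2NEt, CH2Cl2, −78 to 0 °C; then 10, −78 to 0 °C; pH 7 buffer, MeOH, H2O2, 0 °C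
Reagents that add atoms: none
Why: Evans syn aldol reaction, in which the Z-boron enolate 11 adds to the aldehyde through a closed chair transition state on the enolate face remote from the benzyl group of the (S)-auxiliary; this fixes C8'' in its final configuration and C7'' as the (R)-epimer that is inverted in step 7.

**Step 6**
Reactants: 12 syn aldol adduct
Product: 13 methyl (E)-3-[4-({(1R,2R)-1,3-dihydroxy-1-[3-methoxy-4-(triisopropylsilyloxy)phenyl]propan-2-yl}oxy)-3,5-dimethoxyphenyl]acrylate (threo diol)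
Conditions: NaBH4, THF/H2O (4:1), 0 to 25 °C
Reagents that add atoms: none
Why: reductive cleavage of the N-acyl oxazolidinone with NaBH4 in wet THF gives the primary alcohol and returns the auxiliary, while the conjugated methyl ester and both stereocentres should be unaffected.

**Step 7**
Reactants: 13 threo diol
Product: 14 methyl (E)-3-[4-({(1S,2R)-1-[3-methoxy-4-(triisopropylsilyloxy)phenyl]-1,3-bis(4-nitrobenzoyloxy)propan-2-yl}oxy)-3,5-dimethoxyphenyl]acrylate
Conditions: 4-O2NC6H4CO2H (3 equiv), PPh3, DIAD, THF, 0 to 25 °C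
Reagents that add atoms: 4-nitrobenzoic acid, OC(=O)c1ccc(cc1)[N+](=O)[O-]
Why: Mitsunobu reaction with excess acid esterifies the primary hydroxyl and displaces the activated benzylic hydroxyl by SN2 with inversion, converting threo (7''R,8''R) into erythro (7''S,8''R).

**Step 8**
Reactants: 14 bis(4-nitrobenzoate)
Product: 15 methyl (E)-3-[4-({(1S,2R)-1,3-dihydroxy-1-[3-methoxy-4-(triisopropylsilyloxy)phenyl]propan-2-yl}oxy)-3,5-dimethoxyphenyl]acrylate (erythro diol)
Conditions: K2CO3 (cat.), MeOH/THF, 0 °C
Reagents that add atoms: none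
Why: base-catalysed transesterification should remove the two electron-poor aryl esters faster than it touches the methyl cinnamate (degenerate in methanol) or the hindered aryl silyl ether, and no bond to a stereocentre is broken.

**Step 9**
Reactants: 15 erythro diol
Product: 16 methyl (E)-3-[3,5-dimethoxy-4-(DX-oxy)phenyl]acrylate
Conditions: Me2C(OMe)2, PPTS (cat.), acetone, 25 °C
Reagents that add atoms: 2,2-dimethoxypropane, COC(C)(C)OC
Why: acetal exchange ties the 1,3-diol up as a six-membered isopropylidene ketal, a temporary ring that masks both hydroxyls through the hydride, carbonate, allylation and radical steps.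

**Step 10**
Reactants: 16 acetonide ester
Product: 17 (E)-3-[3,5-dimethoxy-4-(DX-oxy)phenyl]prop-2-en-1-ol
Conditions: i-Bu2AlH, CH2Cl2, −78 °C; aqueous KNaC4H4O6 work-up
Reagents that add atoms: none
Why: 1,2-reduction of the α,β-unsaturated ester by i-Bu2AlH at low temperature gives the E-allylic alcohol without conjugate reduction.

**Step 11**
Reactants: 17 allylic alcohol
Product: 18 (E)-3-[3,5-dimethoxy-4-(DX-oxy)phenyl]prop-2-en-1-yl methyl carbonate
Conditions: ClCO2Me, pyridine, CH2Cl2, 0 °C
Reagents that add atoms: methyl chloroformate, COC(Cl)=O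
Why: acylation of the primary allylic alcohol gives the linear cinnamyl carbonate, the standard electrophile for iridium-catalysed allylic substitution.

**Step 12**
Reactants: 19 5-iodovanillin
Product: 20 4-(1,3-dioxolan-2-yl)-2-iodo-6-methoxyphenol
Conditions: HOCH2CH2OH, TsOH·H2O (cat.), toluene, reflux, azeotropic removal of water
Reagents that add atoms: ethylene glycol, OCCO
Why: acid-catalysed acetalisation masks the aldehyde, which makes the phenoxide a better nucleophile and a poorer leaving group for step 13 and keeps the formyl group out of the tin hydride step.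

**Step 13**
Reactants: 18 cinnamyl carbonate; 20 iodophenol dioxolane
Product: 22 2-[4-({(1R)-1-[3,5-dimethoxy-4-(DX-oxy)phenyl]prop-2-en-1-yl}oxy)-3-iodo-5-methoxyphenyl]-1,3-dioxolane, via sodium aryloxide 21 (not isolated)
Conditions: 20, NaH, THF, 0 °C; then 18, [Ir(cod)Cl]2 (2 mol%), (Ra,Rc,Rc)-O,O'-(1,1'-binaphthyl-2,2'-diyl)-N,N-bis(1-phenylethyl)phosphoramidite (4 mol%, pre-activated with n-PrNH2), THF, 25 to 40 °C; water quench
Reagents that add atoms: none
Why: iridium-catalysed asymmetric allylic etherification, in which the cyclometalated phosphoramidite catalyst ionises the linear carbonate and directs the aryloxide to the aryl-substituted allyl terminus, so the branched ether forms with C2 set by the catalyst; (R) is expected with the (Ra,Rc,Rc) ligand by analogy with other cinnamyl electrophiles, and the mirror-image ligand would give the epimer.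

**Step 14**
Reactants: 22 (R)-branched allyl 2-iodoaryl ether
Product: 24 1-({(2R,3S)-2-[3,5-dimethoxy-4-(DX-oxy)phenyl]-5-(1,3-dioxolan-2-yl)-7-methoxy-2,3-dihydro-1-benzofuran-3-yl}methoxy)-2,2,6,6-tetramethylpiperidine, via primary alkyl radical 23 (not isolated)
Conditions: Bu3SnH, TEMPO (each in excess, added in portions), toluene, 70 °C
Reagents that add atoms: TEMPO, CC1(C)CCCC(C)(C)N1[O]
Why: Bu3Sn• (formed as TEMPO abstracts hydrogen from Bu3SnH) removes iodine from C3a, the σ-aryl radical adds to the internal vinyl carbon C3 in a 5-exo-trig closure that forms the O1–C2–C3–C3a–C7a ring, and the resulting primary radical 23 is captured at oxygen by TEMPO; the closest known reaction type is aryl radical cyclisation of allyl 2-iodoaryl ethers and amines with nitroxide trapping. The new stereocentre C3 is controlled by C2: in the envelope-like transition state the C2 aryl group lies pseudo-equatorial and the alkene terminus turns away from it, which should place the CH2O group trans to the aryl group, i.e. (2R,3S). The step needs 5-exo over 6-endo closure, which the geometry of the three-atom C3a–C7a–O1–C2 tether secures, and it needs cyclisation to outrun capture of the aryl radical by TEMPO or Bu3SnH, which the fast unimolecular closure of ortho-allyloxyaryl radicals should secure at the low reagent concentrations kept by portionwise addition. Regiochemistry on the arene is fixed by the iodine, which sits on the only free carbon ortho to O1, the other ortho carbon carrying the methoxy group. The dioxolane, the isopropylidene ketal, the silyl ether and the aryl ethers are inert to tin and nitroxyl radicals.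

**Step 15**
Reactants: 24 TEMPO ether
Product: 25 (2R,3S)-2-[4-({(1S,2R)-1,3-dihydroxy-1-[3-methoxy-4-(triisopropylsilyloxy)phenyl]propan-2-yl}oxy)-3,5-dimethoxyphenyl]-3-(hydroxymethyl)-7-methoxy-2,3-dihydro-1-benzofuran-5-carbaldehyde
Conditions: Zn, AcOH/THF/H2O (3:1:1), 50 °C
Reagents that add atoms: water, O
Why: zinc in acetic acid reduces the N–O bond of the alkoxyamine to unveil the primary alcohol, and the same warm aqueous acid hydrolyses the isopropylidene ketal and the dioxolane, while the benzylic ethers, the aryl silyl ether and all four stereocentres should be left alone.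

**Step 16**
Reactants: 25 silyl-protected target
Product: 26 (2R,3S)-2-(4-{[(1S,2R)-1,3-dihydroxy-1-(4-hydroxy-3-methoxyphenyl)propan-2-yl]oxy}-3,5-dimethoxyphenyl)-3-(hydroxymethyl)-7-methoxy-2,3-dihydro-1-benzofuran-5-carbaldehyde (CID53356209)
Conditions: Bu4NF, AcOH, THF, 0 °C
Reagents that add atoms: none
Why: fluoride-mediated cleavage of the aryl silyl ether, buffered with acetic acid so that the liberated 4-hydroxybenzyl alcohol unit and the aldehyde see no strong base, should give the target.

**Compound list**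
1 | syringaldehyde | COc1cc(C=O)cc(OC)c1O | starting material
2 | methyl (triphenylphosphoranylidene)acetate | COC(=O)C=P(c1ccccc1)(c1ccccc1)c1ccccc1 | starting material
3 | methyl (E)-sinapate | COC(=O)/C=C/c1cc(OC)c(O)c(OC)c1 | intermediate
4 | (S)-4-benzyl-2-oxazolidinone | O=C1N[C@@H](Cc2ccccc2)CO1 | starting material
5 | bromoacetyl bromide | BrCC(Br)=O | starting material
6 | lithium salt of (S)-4-benzyl-2-oxazolidinone | [Li+].O=C1[N-][C@@H](Cc2ccccc2)CO1 | intermediate
7 | (S)-4-benzyl-3-(bromoacetyl)-2-oxazolidinone | O=C(CBr)N1[C@@H](Cc2ccccc2)COC1=O | intermediate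
8 | (S)-4-benzyl-3-({2,6-dimethoxy-4-[(E)-3-methoxy-3-oxoprop-1-enyl]phenoxy}acetyl)-2-oxazolidinone | COC(=O)/C=C/c1cc(OC)c(OCC(=O)N2[C@@H](Cc3ccccc3)COC2=O)c(OC)c1 | intermediate
9 | vanillin | COc1cc(C=O)ccc1O | starting material
10 | 3-methoxy-4-(triisopropylsilyloxy)benzaldehyde | COc1cc(C=O)ccc1O[Si](C(C)C)(C(C)C)C(C)C | intermediate
11 | (Z)-dibutylboron enolate of 8 | CCCCB(CCCC)O/C(=C\Oc1c(OC)cc(/C=C/C(=O)OC)cc1OC)N1[C@@H](Cc2ccccc2)COC1=O | intermediate
12 | (2S,3R) syn aldol adduct on the (S)-auxiliary | COc1cc([C@@H](O)[C@H](Oc2c(OC)cc(/C=C/C(=O)OC)cc2OC)C(=O)N2[C@@H](Cc3ccccc3)COC2=O)ccc1O[Si](C(C)C)(C(C)C)C(C)C | intermediate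
13 | threo (1R,2R) diol | COc1cc([C@@H](O)[C@@H](CO)Oc2c(OC)cc(/C=C/C(=O)OC)cc2OC)ccc1O[Si](C(C)C)(C(C)C)C(C)C | intermediate
14 | (1S,2R) bis(4-nitrobenzoate) | COc1cc([C@H](OC(=O)c2ccc(cc2)[N+](=O)[O-])[C@@H](COC(=O)c2ccc(cc2)[N+](=O)[O-])Oc2c(OC)cc(/C=C/C(=O)OC)cc2OC)ccc1O[Si](C(C)C)(C(C)C)C(C)C | intermediate
15 | erythro (1S,2R) diol | COc1cc([C@H](O)[C@@H](CO)Oc2c(OC)cc(/C=C/C(=O)OC)cc2OC)ccc1O[Si](C(C)C)(C(C)C)C(C)C | intermediate
16 | (4S,5R) isopropylidene ketal, methyl cinnamate | COc1cc([C@@H]2OC(C)(C)OC[C@H]2Oc2c(OC)cc(/C=C/C(=O)OC)cc2OC)ccc1O[Si](C(C)C)(C(C)C)C(C)C | intermediate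
17 | (4S,5R) isopropylidene ketal, E-allylic alcohol | COc1cc([C@@H]2OC(C)(C)OC[C@H]2Oc2c(OC)cc(/C=C/CO)cc2OC)ccc1O[Si](C(C)C)(C(C)C)C(C)C | intermediate
18 | (4S,5R) isopropylidene ketal, E-cinnamyl methyl carbonate | COc1cc([C@@H]2OC(C)(C)OC[C@H]2Oc2c(OC)cc(/C=C/COC(=O)OC)cc2OC)ccc1O[Si](C(C)C)(C(C)C)C(C)C | intermediate
19 | 5-iodovanillin | COc1cc(C=O)cc(I)c1O | starting material
20 | 4-(1,3-dioxolan-2-yl)-2-iodo-6-methoxyphenol | COc1cc(C2OCCO2)cc(I)c1O | intermediate
21 | sodium 4-(1,3-dioxolan-2-yl)-2-iodo-6-methoxyphenoxide | [Na+].COc1cc(C2OCCO2)cc(I)c1[O-] | intermediate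
22 | (R)-branched allyl 2-iodoaryl ether | COc1cc([C@@H]2OC(C)(C)OC[C@H]2Oc2c(OC)cc([C@@H](C=C)Oc3c(OC)cc(C4OCCO4)cc3I)cc2OC)ccc1O[Si](C(C)C)(C(C)C)C(C)C | intermediate
23 | (2R,3R)-dihydrobenzofuran-3-ylmethyl radical | COc1cc([C@@H]2OC(C)(C)OC[C@H]2Oc2c(OC)cc([C@@H]3Oc4c(OC)cc(C5OCCO5)cc4[C@H]3[CH2])cc2OC)ccc1O[Si](C(C)C)(C(C)C)C(C)C | intermediate
24 | (2R,3S)-trans-dihydrobenzofuran, 3-CH2O-TEMPO ether | COc1cc([C@@H]2OC(C)(C)OC[C@H]2Oc2c(OC)cc([C@@H]3Oc4c(OC)cc(C5OCCO5)cc4[C@H]3CON3C(C)(C)CCCC3(C)C)cc2OC)ccc1O[Si](C(C)C)(C(C)C)C(C)C | intermediate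
25 | 4-O-triisopropylsilyl ether of the target | COc1cc([C@H](O)[C@@H](CO)Oc2c(OC)cc([C@@H]3Oc4c(OC)cc(C=O)cc4[C@H]3CO)cc2OC)ccc1O[Si](C(C)C)(C(C)C)C(C)C | intermediate
26 | CID53356209 | COc1cc([C@H](O)[C@@H](CO)Oc2c(OC)cc([C@@H]3Oc4c(OC)cc(C=O)cc4[C@H]3CO)cc2OC)ccc1O | target

**Summary**
Total step count: 16. Longest linear sequence: 13 steps (steps 1, 3, 5 to 11, 13 to 16, from syringaldehyde).

Steps most likely to fail:

1. Step 14. The 5-exo addition may show incomplete facial selectivity, so that the C3 epimer (cis) accompanies 24. The fallback puts C3 under thermodynamic instead of kinetic control. It sets out from 24 (as the epimer mixture). mCPBA with NaHCO3 in CH2Cl2 at 0 °C oxidises the primary alkoxyamine to the C3 aldehyde, and catalytic DBU in CH2Cl2 equilibrates it to the trans (2R,3R)-3-formyl-2,3-dihydrobenzofuran F1. NaBH4 in MeOH at 0 °C then gives the trans 3-hydroxymethyl compound F2. AcOH/THF/H2O at 50 °C removes the dioxolane and the isopropylidene ketal, and the route is rejoined at 25.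

2. Step 13. The hindered, ortho-iodinated aryloxide may attack the allyliridium intermediate slowly or at the wrong terminus, and the branched ether may re-ionise, giving linear ether or eroded enantiopurity. The fallback replaces catalytic allylation by a stereospecific SN2 opening. It sets out from allylic alcohol 17. Sharpless asymmetric epoxidation (Ti(OiPr)4, D-(−)-diethyl tartrate, t-BuOOH, CH2Cl2, −20 °C) gives the (2R,3R)-epoxy alcohol F3. Phenol 20 with K2CO3 in DMF at 60 °C opens the epoxide at the benzylic carbon with inversion, giving the (2R,3S)-3-aryloxy-1,2-diol F4. 1,1'-Thiocarbonyldiimidazole in toluene converts the diol into the cyclic thiocarbonate F5. Corey–Winter fragmentation with P(OMe)3 (or 1,3-dimethyl-2-phenyl-1,3,2-diazaphospholidine at 40 °C) then delivers the terminal alkene, and the route is rejoined at 22.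

3. Step 7. The electron-rich benzylic oxyphosphonium ion may ionise (SN1 instead of SN2), giving retention or elimination and hence threo material. The fallback replaces displacement by oxidation and reduction. It sets out from 13. DDQ in CH2Cl2 at 25 °C oxidises the electron-rich benzylic alcohol selectively to the (R)-α-aryloxy-β-hydroxy ketone F6. Chelation-controlled reduction with Zn(BH4)2 in Et2O at −20 °C (or NaBH4 in MeOH) is expected to favour the erythro diol, and the route is rejoined at 15; any threo isomer formed is 13 itself and can be recycled.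

**Further compounds**
F1 | step 14 | trans (2R,3R)-3-formyl-2,3-dihydrobenzofuran with dioxolane, isopropylidene ketal and silyl ether in place | COc1cc([C@@H]2OC(C)(C)OC[C@H]2Oc2c(OC)cc([C@@H]3Oc4c(OC)cc(C5OCCO5)cc4[C@H]3C=O)cc2OC)ccc1O[Si](C(C)C)(C(C)C)C(C)C
F2 | step 14 | trans (2R,3S)-3-hydroxymethyl-2,3-dihydrobenzofuran with dioxolane, isopropylidene ketal and silyl ether in place | COc1cc([C@@H]2OC(C)(C)OC[C@H]2Oc2c(OC)cc([C@@H]3Oc4c(OC)cc(C5OCCO5)cc4[C@H]3CO)cc2OC)ccc1O[Si](C(C)C)(C(C)C)C(C)C
F3 | step 13 | (2R,3R)-3-aryl-oxiran-2-ylmethanol from 17 | COc1cc([C@@H]2OC(C)(C)OC[C@H]2Oc2c(OC)cc([C@H]3O[C@@H]3CO)cc2OC)ccc1O[Si](C(C)C)(C(C)C)C(C)C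
F4 | step 13 | (2R,3S)-3-aryl-3-(aryloxy)propane-1,2-diol | COc1cc([C@@H]2OC(C)(C)OC[C@H]2Oc2c(OC)cc([C@@H]([C@H](O)CO)Oc3c(OC)cc(C4OCCO4)cc3I)cc2OC)ccc1O[Si](C(C)C)(C(C)C)C(C)C
F5 | step 13 | cyclic thiocarbonate (1,3-dioxolane-2-thione) of F4 | COc1cc([C@@H]2OC(C)(C)OC[C@H]2Oc2c(OC)cc([C@@H]([C@H]5COC(=S)O5)Oc3c(OC)cc(C4OCCO4)cc3I)cc2OC)ccc1O[Si](C(C)C)(C(C)C)C(C)C
F6 | step 7 | (R)-2-aryloxy-3-hydroxy-1-(3-methoxy-4-triisopropylsilyloxyphenyl)propan-1-one | COc1cc(C(=O)[C@@H](CO)Oc2c(OC)cc(/C=C/C(=O)OC)cc2OC)ccc1O[Si](C(C)C)(C(C)C)C(C)C
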